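**Plan**

1. Retrosynthesis: the benzo[7]annulenone is cut at C4a–C5 and C9–C9a (one carbon extruded as CO2) into (−)-epicatechin and a flavan-3-yl gallate whose ring B is 2,3,4-trihydroxyphenyl. This pattern, not 3,4,5, is needed because the flavanyl group of the target sits at C7, next to the tropolone C6–OH.
2. The gallate C–O bond is cut next, then C4–C4a and O1–C2 of ring C of that flavan, which leaves 3,5-bis(benzyloxy)phenol and a 2-methoxy-3-arylpropenal.
3. Enabling feature: in phloroglucinol ring A, O1–C8a–C4a is an enol-type C,O-dinucleophile. With C3 held at the enol-ether (ketone) level, C4 and C2 are the carbonyl and β-carbons of an enal, so O1=C8a–C4a=C4–C3=C2 is a 1-oxatriene that closes by 6π electrocyclisation.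
4. Forward: ring C is annulated first, then hydrolysis to the flavan-3-one, reduction, galloylation and debenzylation; the seven-membered ring arises last by oxidative union with epicatechin.
5. Stereochemistry: C2 and C3 of the galloylated unit come from one dynamic kinetic transfer hydrogenation of the racemic, C2-labile ketone (catalyst sets C3, hydride anti to the aryl group gives cis); the other flavan unit is (−)-epicatechin from the chiral pool.

Key step: step 5

Assumption: the (R,R)-TsDPEN ruthenium catalyst is taken to be the antipode that delivers hydride to the Si face of C3; if the sense is the reverse, the (S,S) complex is used with no other change.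

**Route**

Step 1
Reactants: 1 2,3,4-trihydroxybenzaldehyde
Product: 2 2,3,4-tris(benzyloxy)benzaldehyde
Conditions: BnBr (3.6 equiv), K2CO3 (4 equiv), DMF, 60 °C
Reagents that add atoms: benzyl bromide, BrCc1ccccc1
Why: Williamson ether synthesis (SN2 of the three phenoxides on benzyl bromide), in which the hydrogen-bonded 2-OH is also alkylated in warm DMF and no stereocenter is formed.

Step 2
Reactants: 2 2,3,4-tris(benzyloxy)benzaldehyde; 3 methyl methoxyacetate
Product: 4 methyl (Z)-2-methoxy-3-[2,3,4-tris(benzyloxy)phenyl]prop-2-enoate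
Conditions: NaOMe (1.5 equiv), THF, 0 °C to 50 °C
Reagents that add atoms: none
Why: Claisen-type aldol condensation of the ester enolate with the non-enolisable aldehyde and E1cB loss of hydroxide should give the conjugated 2-methoxyacrylate, the Z isomer (aryl trans to the ester) being the thermodynamic one, and the alkene geometry has no consequence later.

Step 3
Reactants: 4 methyl (Z)-2-methoxy-3-[2,3,4-tris(benzyloxy)phenyl]prop-2-enoate
Product: 5 (Z)-2-methoxy-3-[2,3,4-tris(benzyloxy)phenyl]prop-2-en-1-ol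
Conditions: DIBAL-H (iBu2AlH, 2.4 equiv), CH2Cl2, −78 °C to 0 °C; aqueous Rochelle salt
Reagents that add atoms: none
Why: DIBAL-H 1,2-reduction of a conjugated ester to the allylic alcohol, to which benzyl ethers and the enol ether are inert.

Step 4
Reactants: 5 (Z)-2-methoxy-3-[2,3,4-tris(benzyloxy)phenyl]prop-2-en-1-ol
Product: 6 (Z)-2-methoxy-3-[2,3,4-tris(benzyloxy)phenyl]prop-2-enal
Conditions: activated MnO2 (10 equiv), CH2Cl2, rt
Reagents that add atoms: none
Why: chemoselective MnO2 oxidation of an allylic alcohol to the enal, which should leave the enol ether and the benzyl ethers untouched.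

Step 5
Reactants: 6 (Z)-2-methoxy-3-[2,3,4-tris(benzyloxy)phenyl]prop-2-enal; 7 3,5-bis(benzyloxy)phenol
Product: 10 rac-5,7-bis(benzyloxy)-3-methoxy-2-[2,3,4-tris(benzyloxy)phenyl]-2H-chromene, via benzodioxaborinine adduct 8 (not isolated), via ortho-quinone methide 9 (not isolated)
Conditions: C6F5B(OH)2 (20 mol %), Ph2P(O)OH (20 mol %), toluene, 4 Å MS, 90 °C
Reagents that add atoms: none
Why: The boronic acid condenses with the phenol OH of 7 and binds the aldehyde of 6, so that the aldehyde carbon is delivered to the ortho carbon through a six-membered array (C4–C4a bond) to give dioxaborinine 8; acid-assisted cycloreversion releases the boronic acid and unveils ortho-quinone methide 9. The closest known reaction type is the boronic acid/Brønsted acid-catalysed condensation of phenols with enals to 2H-chromenes (formal [3+3], Knoevenagel-type addition then oxa-6π closure). Ring C closes by thermal disrotatory oxa-6π electrocyclisation of the 1-oxatriene O1=C8a–C4a=C4–C3=C2 in 9, which forms O1–C2 and restores the aromaticity of ring A. The new stereocenter C2 is formed without control, on purpose, because it becomes epimerisable at the ketone stage and is corrected in step 7. The step needs ortho C-attack over O-attack and over the para carbon between the two benzyloxy groups, and 1,2- over 1,4-addition to the enal; the boron tether from the phenol oxygen secures both. The 2-methoxy group fixes C3 at the ketone oxidation level and removes any acidic α-hydrogen from the enal.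

Step 6
Reactants: 10 rac-5,7-bis(benzyloxy)-3-methoxy-2-[2,3,4-tris(benzyloxy)phenyl]-2H-chromene
Product: 11 rac-5,7-bis(benzyloxy)-2-[2,3,4-tris(benzyloxy)phenyl]chroman-3-one
Conditions: 1 M aq. HCl, THF, rt, under argon
Reagents that add atoms: water, O
Why: acid-catalysed enol ether hydrolysis (protonation at C4, hydration of the C3 oxocarbenium ion, loss of methanol) should give the ketone, whose C2 stays racemic as the next step requires.

Step 7
Reactants: 11 rac-5,7-bis(benzyloxy)-2-[2,3,4-tris(benzyloxy)phenyl]chroman-3-one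
Product: 12 (2R,3R)-5,7-bis(benzyloxy)-2-[2,3,4-tris(benzyloxy)phenyl]chroman-3-ol
Conditions: RuCl[(R,R)-TsDPEN](p-cymene) (2 mol %), HCO2H/Et3N (5:2), DMF, 40 °C, under argon
Reagents that add atoms: none
Why: Noyori–Ikariya asymmetric transfer hydrogenation run as a dynamic kinetic resolution, in which C2–H (flanked by the ketone, O1 and the aryl ring) epimerises through the enol faster than reduction while the catalyst reduces the (2R)-ketone from the C3 face anti to the aryl group, so that C3 (R) is set by the catalyst and C2 (R) by selection in a cis relationship.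

Step 8
Reactants: 12 (2R,3R)-5,7-bis(benzyloxy)-2-[2,3,4-tris(benzyloxy)phenyl]chroman-3-ol; 13 3,4,5-tris(benzyloxy)benzoic acid
Product: 14 (2R,3R)-5,7-bis(benzyloxy)-2-[2,3,4-tris(benzyloxy)phenyl]chroman-3-yl 3,4,5-tris(benzyloxy)benzoate
Conditions: EDC·HCl (1.5 equiv), DMAP (0.5 equiv), CH2Cl2, rt
Reagents that add atoms: none
Why: Steglich esterification (carbodiimide activation, DMAP acyl transfer) acylates the C3 oxygen with retention, since no bond to C3 is broken.

Step 9
Reactants: 14 (2R,3R)-5,7-bis(benzyloxy)-2-[2,3,4-tris(benzyloxy)phenyl]chroman-3-yl 3,4,5-tris(benzyloxy)benzoate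
Product: 15 (2R,3R)-5,7-dihydroxy-2-(2,3,4-trihydroxyphenyl)chroman-3-yl 3,4,5-trihydroxybenzoate
Conditions: H2 (1 atm), Pd(OH)2/C, THF/MeOH, rt; isolation under argon
Reagents that add atoms: none
Why: heterogeneous hydrogenolysis of the eight benzyl ethers under neutral conditions should spare the gallate ester and the C2–O1 bond of the chroman and touches no stereocenter.

Step 10
Reactants: 15 (2R,3R)-5,7-dihydroxy-2-(2,3,4-trihydroxyphenyl)chroman-3-yl 3,4,5-trihydroxybenzoate; 16 (−)-epicatechin
Product: 19 (2R,3R)-5,7-dihydroxy-2-{3,4,6-trihydroxy-5-oxo-1-[(2R,3R)-3,5,7-trihydroxychroman-2-yl]-5H-benzo[7]annulen-7-yl}chroman-3-yl 3,4,5-trihydroxybenzoate, via epicatechin ortho-quinone 17 (not isolated), via biaryl adduct 18 (not isolated)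
Conditions: mushroom tyrosinase, air (O2), citrate–phosphate buffer pH 5.5, 25 °C
Reagents that add atoms: none
Why: biomimetic oxidative benzotropolone annulation of a catechol with a pyrogallol (the purpurogallin-type condensation), in which tyrosinase oxidises the catechol of 16 to 17, ring-B carbon C5′ of 15 (ortho to 4′-OH, para to 2′-OH) adds in conjugate fashion to C6′ of 17 to give 18, and renewed oxidation, closure of the catechol carbon onto the central C3′ carbonyl, hydration and loss of C4′ as CO2 should leave the seven-membered ring with the flavanyl group next to the tropolone hydroxyl, the four stereocenters being untouched at pH 5.5.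

**Compound list**

1 | 2,3,4-trihydroxybenzaldehyde | O=Cc1ccc(O)c(O)c1O | starting material
2 | 2,3,4-tris(benzyloxy)benzaldehyde | O=Cc1ccc(OCc2ccccc2)c(OCc2ccccc2)c1OCc1ccccc1 | intermediate
3 | methyl methoxyacetate | COCC(=O)OC | starting material
4 | methyl (Z)-2-methoxy-3-[2,3,4-tris(benzyloxy)phenyl]prop-2-enoate | COC(=O)/C(OC)=C/c1ccc(OCc2ccccc2)c(OCc2ccccc2)c1OCc1ccccc1 | intermediate
5 | (Z)-2-methoxy-3-[2,3,4-tris(benzyloxy)phenyl]prop-2-en-1-ol | OC/C(OC)=C/c1ccc(OCc2ccccc2)c(OCc2ccccc2)c1OCc1ccccc1 | intermediate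
6 | (Z)-2-methoxy-3-[2,3,4-tris(benzyloxy)phenyl]prop-2-enal | O=C/C(OC)=C/c1ccc(OCc2ccccc2)c(OCc2ccccc2)c1OCc1ccccc1 | intermediate
7 | 3,5-bis(benzyloxy)phenol | Oc1cc(OCc2ccccc2)cc(OCc2ccccc2)c1 | starting material
8 | benzodioxaborinine adduct, 5,7-bis(benzyloxy)-4-{(Z)-1-methoxy-2-[2,3,4-tris(benzyloxy)phenyl]ethenyl}-2-(pentafluorophenyl)-4H-1,3,2-benzodioxaborinine (racemic) | CO/C(=C\c1ccc(OCc2ccccc2)c(OCc2ccccc2)c1OCc1ccccc1)C1OB(c2c(F)c(F)c(F)c(F)c2F)Oc2cc(OCc3ccccc3)cc(OCc3ccccc3)c21 | intermediate
9 | ortho-quinone methide, 3,5-bis(benzyloxy)-6-{(Z)-2-methoxy-3-[2,3,4-tris(benzyloxy)phenyl]prop-2-enylidene}cyclohexa-2,4-dien-1-one | CO/C(=C\c1ccc(OCc2ccccc2)c(OCc2ccccc2)c1OCc1ccccc1)/C=C1\C(=O)C=C(OCc2ccccc2)C=C1OCc1ccccc1 | intermediate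
10 | rac-5,7-bis(benzyloxy)-3-methoxy-2-[2,3,4-tris(benzyloxy)phenyl]-2H-chromene | COC1=Cc2c(OCc3ccccc3)cc(OCc3ccccc3)cc2OC1c1ccc(OCc2ccccc2)c(OCc2ccccc2)c1OCc1ccccc1 | intermediate
11 | rac-5,7-bis(benzyloxy)-2-[2,3,4-tris(benzyloxy)phenyl]chroman-3-one | O=C1Cc2c(OCc3ccccc3)cc(OCc3ccccc3)cc2OC1c1ccc(OCc2ccccc2)c(OCc2ccccc2)c1OCc1ccccc1 | intermediate
12 | (2R,3R)-5,7-bis(benzyloxy)-2-[2,3,4-tris(benzyloxy)phenyl]chroman-3-ol | O[C@@H]1Cc2c(OCc3ccccc3)cc(OCc3ccccc3)cc2O[C@@H]1c1ccc(OCc2ccccc2)c(OCc2ccccc2)c1OCc1ccccc1 | intermediate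
13 | 3,4,5-tris(benzyloxy)benzoic acid | OC(=O)c1cc(OCc2ccccc2)c(OCc2ccccc2)c(OCc2ccccc2)c1 | starting material
14 | (2R,3R)-5,7-bis(benzyloxy)-2-[2,3,4-tris(benzyloxy)phenyl]chroman-3-yl 3,4,5-tris(benzyloxy)benzoate | O=C(O[C@@H]1Cc2c(OCc3ccccc3)cc(OCc3ccccc3)cc2O[C@@H]1c1ccc(OCc2ccccc2)c(OCc2ccccc2)c1OCc1ccccc1)c1cc(OCc2ccccc2)c(OCc2ccccc2)c(OCc2ccccc2)c1 | intermediate
15 | (2R,3R)-5,7-dihydroxy-2-(2,3,4-trihydroxyphenyl)chroman-3-yl 3,4,5-trihydroxybenzoate | O=C(O[C@@H]1Cc2c(O)cc(O)cc2O[C@@H]1c1ccc(O)c(O)c1O)c1cc(O)c(O)c(O)c1 | intermediate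
16 | (−)-epicatechin, (2R,3R)-2-(3,4-dihydroxyphenyl)chroman-3,5,7-triol | O[C@@H]1Cc2c(O)cc(O)cc2O[C@@H]1c1ccc(O)c(O)c1 | starting material
17 | epicatechin ortho-quinone, 4-[(2R,3R)-3,5,7-trihydroxychroman-2-yl]cyclohexa-3,5-diene-1,2-dione | O[C@@H]1Cc2c(O)cc(O)cc2O[C@@H]1C1=CC(=O)C(=O)C=C1 | intermediate
18 | biaryl adduct, (2R,3R)-2-{5-[4,5-dihydroxy-2-((2R,3R)-3,5,7-trihydroxychroman-2-yl)phenyl]-2,3,4-trihydroxyphenyl}-5,7-dihydroxychroman-3-yl 3,4,5-trihydroxybenzoate | O=C(O[C@@H]1Cc2c(O)cc(O)cc2O[C@@H]1c1cc(-c2cc(O)c(O)cc2[C@H]2Oc3cc(O)cc(O)c3C[C@H]2O)c(O)c(O)c1O)c1cc(O)c(O)c(O)c1 | intermediate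
19 | (2R,3R)-5,7-dihydroxy-2-{3,4,6-trihydroxy-5-oxo-1-[(2R,3R)-3,5,7-trihydroxychroman-2-yl]-5H-benzo[7]annulen-7-yl}chroman-3-yl 3,4,5-trihydroxybenzoate | O=C(O[C@@H]1Cc2c(O)cc(O)cc2O[C@@H]1c1ccc2c([C@H]3Oc4cc(O)cc(O)c4C[C@H]3O)cc(O)c(O)c2c(=O)c1O)c1cc(O)c(O)c(O)c1 | target

**Step count**

Total steps: 10. Longest linear sequence: 10 steps (1 to 19 through 2, 4, 5, 6, 10, 11, 12, 14 and 15).

**Steps most likely to fail**

Step 10. The oxidation may lack selectivity. The epicatechin quinone can couple with itself or with the nucleophilic A rings, it can attack the galloyl ring in place of ring B of 15, and the benzotropolone can be oxidised further. The fallback sets out from 15 and 16 and comes back at 19, and it separates oxidation from coupling. Epicatechin 16 alone is oxidised with Ag2O in acetonitrile at 0 °C and filtered to give a solution of ortho-quinone 17. About three equivalents are added slowly to 15 in acetonitrile/pH 4.5 buffer under argon. The first equivalent is captured by conjugate addition to give 18; the others act as the stoichiometric oxidant for the ring expansion with loss of CO2 and are returned as 16. Neither enzyme nor dioxygen then meets the free triol of 15. This fallback makes no compound outside the list (F0).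

Step 5. The templated ortho-hydroxyalkylation may stall on the electron-rich enal, or the acid may divert the enol ether before the electrocyclisation. The fallback sets out from 5 and 7 and comes back at 10; it forms the two bonds in separate operations and reaches the same quinone methide by dehydrogenation. Friedel–Crafts allylation of 7 with allylic alcohol 5 on montmorillonite K10 in CH2Cl2 should give 3,5-bis(benzyloxy)-2-{(Z)-2-methoxy-3-[2,3,4-tris(benzyloxy)phenyl]prop-2-enyl}phenol F1. DDQ in benzene then abstracts hydride from the doubly activated CH2 to give ortho-quinone methide 9, which closes to 10.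

Step 7. Epimerisation at C2 may be slower than reduction, or the catalyst may discriminate poorly between the two faces of a ketone that has a benzylic carbon on each side; either lowers the enantiomeric and diastereomeric purity. The fallback sets out from 11 and comes back at 12 and uses substrate control followed by resolution. Lithium tri-sec-butylborohydride, LiBH(s-Bu)3, in THF at −78 °C should attack anti to the aryl group and give the racemic cis-alcohol rac-(2R*,3R*)-5,7-bis(benzyloxy)-2-[2,3,4-tris(benzyloxy)phenyl]chroman-3-ol F2. Preparative chromatography on a chiral stationary phase gives 12. The unwanted (2S,3S)-5,7-bis(benzyloxy)-2-[2,3,4-tris(benzyloxy)phenyl]chroman-3-ol F3 is oxidised back to 11 with Dess–Martin periodinane and recycled.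

**Further compounds**

F0 | step 10 | none | none
F1 | step 5 | 3,5-bis(benzyloxy)-2-{(Z)-2-methoxy-3-[2,3,4-tris(benzyloxy)phenyl]prop-2-enyl}phenol | CO/C(Cc1c(O)cc(OCc2ccccc2)cc1OCc1ccccc1)=C\c1ccc(OCc2ccccc2)c(OCc2ccccc2)c1OCc1ccccc1
F2 | step 7 | rac-(2R*,3R*)-5,7-bis(benzyloxy)-2-[2,3,4-tris(benzyloxy)phenyl]chroman-3-ol (both enantiomers) | O[C@@H]1Cc2c(OCc3ccccc3)cc(OCc3ccccc3)cc2O[C@@H]1c1ccc(OCc2ccccc2)c(OCc2ccccc2)c1OCc1ccccc1.O[C@H]1Cc2c(OCc3ccccc3)cc(OCc3ccccc3)cc2O[C@H]1c1ccc(OCc2ccccc2)c(OCc2ccccc2)c1OCc1ccccc1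
F3 | step 7 | (2S,3S)-5,7-bis(benzyloxy)-2-[2,3,4-tris(benzyloxy)phenyl]chroman-3-ol | O[C@H]1Cc2c(OCc3ccccc3)cc(OCc3ccccc3)cc2O[C@H]1c1ccc(OCc2ccccc2)c(OCc2ccccc2)c1OCc1ccccc1
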